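Ring A is disconnected at C3'–C4' and C5'–C6'. Its contiguous C1' (acyl), C2' (methoxy), C3' (benzyl) and unsubstituted C6' map onto C5, C4, C3 and C6 of a 5-carbomethoxy-2-pyrone, so only C4' with its oxygen and C5' must be added. Heating pyrone 8, which already carries the methoxy group and the protected 2-hydroxybenzyl arm, with a ketene bis(silyl) acetal should effect an inverse-electron-demand Diels–Alder reaction; loss of carbon dioxide and silanol then delivers the complete tetrasubstituted benzoate, with the C4' hydroxyl as its only free phenol, in one operation. The ester is then converted into the dihydrochalcone ketone, and a single hydrogenolysis frees both phenols.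

Key step: step 5

Remark on the chemistry: the target has no stereocentre, so no stereocontrol is required; the bicyclic adduct of step 5 is racemic and its stereocentres vanish on aromatisation.

Step 1
Reactants: 1 dimethyl 3-oxopentanedioate; 2 trimethyl orthoformate
Product: 4 methyl 4-hydroxy-2-oxo-2H-pyran-5-carboxylate, via dimethyl 2-(methoxymethylidene)-3-oxopentanedioate 3 (not isolated)
Conditions: Ac2O, 120 °C; evaporate; then 1 M aq HCl, rt to 50 °C
Reagents that add atoms: water, O
Why: Orthoformate condensation at one activated methylene (Claisen-type alkoxymethylenation driven by Ac2O) should give enol ether 3, whose acid hydrolysis to the hydroxymethylene compound is followed by lactonisation onto the distal ester, a known route to 4-hydroxy-2-pyrone-5-carboxylates.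

Step 2
Reactants: 4 methyl 4-hydroxy-2-oxo-2H-pyran-5-carboxylate; 5 2-(benzyloxy)benzaldehyde
Product: 7 methyl 3-[2-(benzyloxy)benzyl]-4-hydroxy-2-oxo-2H-pyran-5-carboxylate, via methyl 3-[2-(benzyloxy)benzylidene]-2,4-dioxo-3,4-dihydro-2H-pyran-5-carboxylate 6 (not isolated)
Conditions: Hantzsch ester (diethyl 2,6-dimethyl-1,4-dihydropyridine-3,5-dicarboxylate), L-proline (cat), CH2Cl2, rt
Reagents that add atoms: none
Why: Knoevenagel condensation at C3, the only free nucleophilic carbon of the vinylogous acid, should give alkylidene 6, which is reduced at once by conjugate hydride transfer from the dihydropyridine (three-component reductive alkylation) so that addition of a second pyrone is outrun.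

Step 3
Reactants: 7 methyl 3-[2-(benzyloxy)benzyl]-4-hydroxy-2-oxo-2H-pyran-5-carboxylate
Product: 8 methyl 3-[2-(benzyloxy)benzyl]-4-methoxy-2-oxo-2H-pyran-5-carboxylate
Conditions: Me2SO4, K2CO3, acetone, reflux
Reagents that add atoms: dimethyl sulfate, COS(=O)(=O)OC
Why: Williamson-type O-alkylation of the potassium salt of the vinylogous acid with a hard methylating agent is the standard way to 4-methoxy-2-pyrones, the 4-oxygen being the more nucleophilic site of the ambident anion and C3 being already substituted.

Step 4
Reactants: 9 trimethylsilyl acetate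
Product: 11 1,1-bis(trimethylsilyloxy)ethene, via lithium 1-(trimethylsilyloxy)ethenolate 10 (not isolated)
Conditions: LiN(iPr)2, THF, −78 °C; then Me3SiCl, −78 °C to rt; distil
Reagents that add atoms: chlorotrimethylsilane, C[Si](C)(C)Cl
Why: Kinetic deprotonation of the silyl ester and O-silylation of the resulting ester enolate (silyl ketene acetal formation) is the established preparation of ketene bis(trimethylsilyl) acetals.

Step 5
Reactants: 8 methyl 3-[2-(benzyloxy)benzyl]-4-methoxy-2-oxo-2H-pyran-5-carboxylate; 11 1,1-bis(trimethylsilyloxy)ethene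
Product: 15 methyl 3-[2-(benzyloxy)benzyl]-4-hydroxy-2-methoxybenzoate, via racemic methyl 4-[2-(benzyloxy)benzyl]-5-methoxy-3-oxo-8,8-bis(trimethylsilyloxy)-2-oxabicyclo[2.2.2]oct-5-ene-6-carboxylate 12 (not isolated), via methyl 5-[2-(benzyloxy)benzyl]-6-methoxy-4,4-bis(trimethylsilyloxy)cyclohexa-1,5-diene-1-carboxylate 13 (not isolated), via methyl 3-[2-(benzyloxy)benzyl]-2-methoxy-4-(trimethylsilyloxy)benzoate 14 (not isolated)
Conditions: 11 (excess), toluene, sealed tube, 130 °C; evaporate; then 1 M HCl, THF, rt
Reagents that add atoms: none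
Why: The electron-rich ketene acetal 11 and the electron-poor diene of pyrone 8 should combine in a concerted but asynchronous inverse-electron-demand [4+2] cycloaddition across C3 and C6 of the pyrone to give bridged lactone 12, which expels carbon dioxide by retro-[4+2] to diene 13 and then aromatises by 1,2-elimination of trimethylsilanol to silyl ether 14, hydrolysed to phenol 15 on work-up. The closest known reaction type is the thermal conversion of 5-carboalkoxy-2-pyrones into benzoates with ketene acetals, with loss of carbon dioxide and an alcohol. Ring A is closed as a six-membered carbocycle by intermolecular [4+2] cycloaddition, its C3'–C4' and C5'–C6' bonds both arising in that event. No stereocentre has to be controlled, since the two bridgehead centres of racemic 12 are locked cis by the bicycle and disappear on aromatisation. The step needs regioselectivity, and the C5 ester secures it by making C6 the electrophilic diene terminus, so that the nucleophilic CH2 of 11 bonds to C6 and the acetal carbon to the benzyl-bearing C3, which puts the oxygen on C4'. It also needs a single mode of aromatisation, secured because only the bis(silyloxy) carbon carries a leaving group next to the new CH2 while the methoxy group sits on an sp2 carbon.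

Step 6
Reactants: 15 methyl 3-[2-(benzyloxy)benzyl]-4-hydroxy-2-methoxybenzoate
Product: 16 methyl 4-(benzyloxy)-3-[2-(benzyloxy)benzyl]-2-methoxybenzoate
Conditions: BnBr, K2CO3, DMF, rt to 50 °C
Reagents that add atoms: benzyl bromide, BrCc1ccccc1
Why: Williamson etherification of the phenol removes the acidic OH that would deactivate the ester in the next step and makes both phenol protecting groups benzyl ethers that can be removed together at the end.

Step 7
Reactants: 16 methyl 4-(benzyloxy)-3-[2-(benzyloxy)benzyl]-2-methoxybenzoate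
Product: 17 4-(benzyloxy)-3-[2-(benzyloxy)benzyl]-N,2-dimethoxy-N-methylbenzamide
Conditions: MeNH(OMe)·HCl, iPrMgCl, THF, −20 to 0 °C
Reagents that add atoms: N,O-dimethylhydroxylamine hydrochloride, CNOC.Cl
Why: The chloromagnesium amide of N,O-dimethylhydroxylamine formed in the flask should attack the methyl ester much faster than the hindered iPrMgCl does (direct aminolysis of an ester to a Weinreb amide), while the benzyl and methyl aryl ethers are inert.

Step 8
Reactants: 17 4-(benzyloxy)-3-[2-(benzyloxy)benzyl]-N,2-dimethoxy-N-methylbenzamide; 18 (2-phenylethyl)magnesium chloride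
Product: 20 1-{4-(benzyloxy)-3-[2-(benzyloxy)benzyl]-2-methoxyphenyl}-3-phenylpropan-1-one, via racemic chloromagnesium 1-{4-(benzyloxy)-3-[2-(benzyloxy)benzyl]-2-methoxyphenyl}-1-[methoxy(methyl)amino]-3-phenylpropan-1-olate 19 (not isolated)
Conditions: PhCH2CH2MgCl, THF, 0 °C to rt; then 1 M HCl
Reagents that add atoms: none
Why: In this Weinreb ketone synthesis the Grignard reagent should add once to give the chelated tetrahedral adduct 19, which persists until acidic work-up and therefore cannot over-add.

Step 9
Reactants: 20 1-{4-(benzyloxy)-3-[2-(benzyloxy)benzyl]-2-methoxyphenyl}-3-phenylpropan-1-one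
Product: 21 1-[4-hydroxy-3-(2-hydroxybenzyl)-2-methoxyphenyl]-3-phenylpropan-1-one
Conditions: H2 (1 atm), 10% Pd/C, EtOAc, rt; stopped after uptake of two equivalents of H2
Reagents that add atoms: none
Why: Hydrogenolysis of the two benzyl aryl ethers over Pd/C is much faster than reduction of the aryl alkyl ketone, which is deactivated by its ortho-methoxy and para-oxygen donors, so both phenols should be freed with the carbonyl intact.

Compound list
1 | dimethyl 3-oxopentanedioate | COC(=O)CC(=O)CC(=O)OC | starting material
2 | trimethyl orthoformate | COC(OC)OC | starting material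
3 | dimethyl 2-(methoxymethylidene)-3-oxopentanedioate (alkene geometry not defined) | COC=C(C(=O)OC)C(=O)CC(=O)OC | intermediate
4 | methyl 4-hydroxy-2-oxo-2H-pyran-5-carboxylate | COC(=O)C1=COC(=O)C=C1O | intermediate
5 | 2-(benzyloxy)benzaldehyde | O=Cc1ccccc1OCc1ccccc1 | starting material
6 | methyl 3-[2-(benzyloxy)benzylidene]-2,4-dioxo-3,4-dihydro-2H-pyran-5-carboxylate (alkene geometry not defined) | COC(=O)C1=COC(=O)C(=Cc2ccccc2OCc2ccccc2)C1=O | intermediate
7 | methyl 3-[2-(benzyloxy)benzyl]-4-hydroxy-2-oxo-2H-pyran-5-carboxylate | COC(=O)C1=COC(=O)C(Cc2ccccc2OCc2ccccc2)=C1O | intermediate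
8 | methyl 3-[2-(benzyloxy)benzyl]-4-methoxy-2-oxo-2H-pyran-5-carboxylate | COC(=O)C1=COC(=O)C(Cc2ccccc2OCc2ccccc2)=C1OC | intermediate
9 | trimethylsilyl acetate | CC(=O)O[Si](C)(C)C | starting material
10 | lithium 1-(trimethylsilyloxy)ethenolate | [Li+].[O-]C(=C)O[Si](C)(C)C | intermediate
11 | 1,1-bis(trimethylsilyloxy)ethene | C=C(O[Si](C)(C)C)O[Si](C)(C)C | intermediate
12 | methyl 4-[2-(benzyloxy)benzyl]-5-methoxy-3-oxo-8,8-bis(trimethylsilyloxy)-2-oxabicyclo[2.2.2]oct-5-ene-6-carboxylate (racemic, one enantiomer drawn; bridgeheads C1 and C4 joined by the lactone bridge) | O=C1O[C@H]2CC(O[Si](C)(C)C)(O[Si](C)(C)C)[C@]1(Cc3ccccc3OCc3ccccc3)C(OC)=C2C(=O)OC | intermediate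
13 | methyl 5-[2-(benzyloxy)benzyl]-6-methoxy-4,4-bis(trimethylsilyloxy)cyclohexa-1,5-diene-1-carboxylate | COC(=O)C1=CCC(O[Si](C)(C)C)(O[Si](C)(C)C)C(Cc2ccccc2OCc2ccccc2)=C1OC | intermediate
14 | methyl 3-[2-(benzyloxy)benzyl]-2-methoxy-4-(trimethylsilyloxy)benzoate | COC(=O)c1ccc(O[Si](C)(C)C)c(Cc2ccccc2OCc2ccccc2)c1OC | intermediate
15 | methyl 3-[2-(benzyloxy)benzyl]-4-hydroxy-2-methoxybenzoate | COC(=O)c1ccc(O)c(Cc2ccccc2OCc2ccccc2)c1OC | intermediate
16 | methyl 4-(benzyloxy)-3-[2-(benzyloxy)benzyl]-2-methoxybenzoate | COC(=O)c1ccc(OCc2ccccc2)c(Cc2ccccc2OCc2ccccc2)c1OC | intermediate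
17 | 4-(benzyloxy)-3-[2-(benzyloxy)benzyl]-N,2-dimethoxy-N-methylbenzamide | CON(C)C(=O)c1ccc(OCc2ccccc2)c(Cc2ccccc2OCc2ccccc2)c1OC | intermediate
18 | (2-phenylethyl)magnesium chloride, PhCH2CH2MgCl (commercial THF solution) | Cl[Mg]CCc1ccccc1 | starting material
19 | chloromagnesium 1-{4-(benzyloxy)-3-[2-(benzyloxy)benzyl]-2-methoxyphenyl}-1-[methoxy(methyl)amino]-3-phenylpropan-1-olate (racemic) | CON(C)C(O[Mg]Cl)(CCc1ccccc1)c1ccc(OCc2ccccc2)c(Cc2ccccc2OCc2ccccc2)c1OC | intermediate
20 | 1-{4-(benzyloxy)-3-[2-(benzyloxy)benzyl]-2-methoxyphenyl}-3-phenylpropan-1-one | COc1c(C(=O)CCc2ccccc2)ccc(OCc2ccccc2)c1Cc1ccccc1OCc1ccccc1 | intermediate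
21 | 1-[4-hydroxy-3-(2-hydroxybenzyl)-2-methoxyphenyl]-3-phenylpropan-1-one | COc1c(C(=O)CCc2ccccc2)ccc(O)c1Cc1ccccc1O | target

Total step count: 9

Longest linear sequence: 8 steps (steps 1, 2, 3, 5, 6, 7, 8 and 9 from compound 1); step 4 is a one-step branch that supplies 11.

Steps most likely to fail

Step 5. The cycloaddition may stall because the 4-methoxy group makes the diene too electron-rich, so that thermal silyl migration in 11, or conjugate addition at C6 followed by opening of the lactone ring, overtakes ring closure. The fallback keeps the same ring construction but uses a more electron-poor diene and sets the methyl ether afterwards. Setting out from 7, the 4-hydroxyl is acetylated (Ac2O, pyridine, 0 °C) to methyl 4-acetoxy-3-[2-(benzyloxy)benzyl]-2-oxo-2H-pyran-5-carboxylate F1. Its acyloxy group donates far less than methoxy and should let the cycloaddition with 11 run at lower temperature. The same loss of carbon dioxide and trimethylsilanol would give methyl 2-acetoxy-3-[2-(benzyloxy)benzyl]-4-(trimethylsilyloxy)benzoate F2, which is not isolated but stirred with K2CO3 in MeOH to remove the acetyl and silyl groups, giving methyl 3-[2-(benzyloxy)benzyl]-2,4-dihydroxybenzoate F3. The 4-hydroxyl, the only one not hydrogen-bonded to the ester, is then benzylated selectively (BnBr, K2CO3, acetone, reflux) to methyl 4-(benzyloxy)-3-[2-(benzyloxy)benzyl]-2-hydroxybenzoate F4. Methylation of the remaining chelated phenol (MeI, K2CO3, DMF, 50 °C) comes back to the route at 16.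

Step 3. The ambident pyrone anion may be methylated at the lactone carbonyl oxygen, giving the isomeric 2-methoxy-4-pyranone, or react sluggishly because the 4-hydroxyl is flanked on both sides and hydrogen-bonded to the ester. The fallback forms the C4–O bond instead of the O–CH3 bond, so the position of the ether is fixed by the carbon that is attacked. Setting out from 7, POCl3 and Et3N (MeCN, 60 °C) should give methyl 3-[2-(benzyloxy)benzyl]-4-chloro-2-oxo-2H-pyran-5-carboxylate F5. Addition–elimination of NaOMe (one equivalent, MeOH, −10 °C) at C4, a vinylogous acyl chloride position, comes back to the route at 8.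

Step 2. Alkylidene 6 may be intercepted by a second molecule of 4 faster than hydride is transferred, which would consume the pyrone in a bis-adduct. The fallback separates trapping from reduction. Setting out from 4 and 5, thiophenol (EtOH, catalytic piperidinium acetate, rt) should capture 6 as racemic methyl 3-{[2-(benzyloxy)phenyl](phenylsulfanyl)methyl}-4-hydroxy-2-oxo-2H-pyran-5-carboxylate F6. Desulfurisation of the benzylic sulfide with deactivated Raney nickel (acetone, rt) comes back to the route at 7.

Further compounds
F1 | step 5 | methyl 4-acetoxy-3-[2-(benzyloxy)benzyl]-2-oxo-2H-pyran-5-carboxylate | COC(=O)C1=COC(=O)C(Cc2ccccc2OCc2ccccc2)=C1OC(C)=O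
F2 | step 5 | methyl 2-acetoxy-3-[2-(benzyloxy)benzyl]-4-(trimethylsilyloxy)benzoate | COC(=O)c1ccc(O[Si](C)(C)C)c(Cc2ccccc2OCc2ccccc2)c1OC(C)=O
F3 | step 5 | methyl 3-[2-(benzyloxy)benzyl]-2,4-dihydroxybenzoate | COC(=O)c1ccc(O)c(Cc2ccccc2OCc2ccccc2)c1O
F4 | step 5 | methyl 4-(benzyloxy)-3-[2-(benzyloxy)benzyl]-2-hydroxybenzoate | COC(=O)c1ccc(OCc2ccccc2)c(Cc2ccccc2OCc2ccccc2)c1O
F5 | step 3 | methyl 3-[2-(benzyloxy)benzyl]-4-chloro-2-oxo-2H-pyran-5-carboxylate | COC(=O)C1=COC(=O)C(Cc2ccccc2OCc2ccccc2)=C1Cl
F6 | step 2 | methyl 3-{[2-(benzyloxy)phenyl](phenylsulfanyl)methyl}-4-hydroxy-2-oxo-2H-pyran-5-carboxylate (racemic) | COC(=O)C1=COC(=O)C(C(Sc2ccccc2)c2ccccc2OCc2ccccc2)=C1O
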